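**Retrosynthetic overview**

1. Xestin B ⇐ invertive methanolysis at C6 and esterification of a bridged peroxy-lactone (2,6,7-trioxabicyclo[3.2.2]nonenone). Its lactone bridge C6–O–CO–CH2–C3 is a temporary ring absent from the target ⇐ tert-butyl ester of the (3R)-dioxinol.
2. Key disconnection: the O2–C3 bond of the 3,6-dihydro-1,2-dioxine. It is closed by a catalytic enantioselective 6-exo-trig peroxy-Michael addition of the C6 perhydrate formed in the flask from an achiral (2E,4Z)-6-oxo-2,4-dienoate and H2O2.
3. Enabling feature: the cis C4=C5 alkene (the later ring alkene) holds the C6 ketone, which takes up H2O2 reversibly, within reach of C3, the β-carbon of the C2=C3 enoate. C6 stays epimerisable and is funnelled afterwards.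
4. Keto dienoate ⇐ dearomatising photooxygenation of a 2-alkylfuran (furan C2–C5 become C6–C3) and Wittig olefination; the furan ⇐ furan + 1,12-dibromododecane + sorbyl acetate.
5. Ring order: dioxine ring (step 4), then the temporary seven-membered lactone ring (step 5), reopened in step 6.

Key step: step 4

Assumption: of the two pseudoenantiomers of the squaramide catalyst, the one that gives the (3R) peroxide is meant.
Assumption: 5 and 8 are taken as commercial (5 is otherwise one acetylation from sorbyl alcohol); atom numbers C3–C6 refer to the dioxine ring and coincide with the chain numbers of 11.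

**Step 1**
Reactants: 1 furan; 2 1,12-dibromododecane
Product: 4 2-(12-bromododecyl)furan, via 2-furyllithium 3 (not isolated)
Conditions: n-BuLi, THF, −78 to 0 °C; then 2 (3 equiv), THF, 0 °C to rt
Reagents that add atoms: none
Why: α-lithiation of furan and SN2 alkylation of 2-furyllithium by a primary bromide are standard (lithiation–alkylation), and the excess of the symmetric dibromide keeps the second bromide for step 2.

**Step 2**
Reactants: 4 2-(12-bromododecyl)furan; 5 (2E,4E)-hexa-2,4-dien-1-yl acetate
Product: 7 2-[(14E,16E)-octadeca-14,16-dien-1-yl]furan, via Grignard reagent 6 (not isolated)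
Conditions: Mg, THF, 40 °C; then 5, Li2CuCl4 (3 mol%), THF, −20 to 0 °C
Reagents that add atoms: none
Why: the Li2CuCl4-catalysed coupling of a primary alkyl Grignard reagent with an allylic acetate (Kochi coupling) should alkylate sorbyl acetate at its CH2–O carbon with the E,E diene kept, as in dienyl pheromone syntheses; no stereocenter is formed.

**Step 3**
Reactants: 7 2-[(14E,16E)-octadeca-14,16-dien-1-yl]furan; 8 (tert-butoxycarbonylmethylene)triphenylphosphorane
Product: 11 tert-butyl (2E,4Z,20E,22E)-6-oxotetracosa-2,4,20,22-tetraenoate, via furan endoperoxide 9 (not isolated), via (Z)-4-oxoenal 10 (not isolated)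
Conditions: O2, visible light, tetraphenylporphyrin (cat.), CH2Cl2, −78 °C; Me2S, −78 to 0 °C; then 8, 0 °C to rt, dark
Reagents that add atoms: dioxygen, O=O
Why: singlet oxygen should add [4+2] to the electron-rich furan much faster than to the acyclic chain diene, Me2S reduction of the endoperoxide opens it to the cis-enedione (the Z alkene is the former furan C3=C4 bond), and the stabilised ylide olefinates only the aldehyde with E selectivity (dearomatising furan photooxygenation followed by Wittig reaction).

**Step 4**
Reactants: 11 tert-butyl (2E,4Z,20E,22E)-6-oxotetracosa-2,4,20,22-tetraenoate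
Product: 13 tert-butyl 2-[(3R)-6-hydroxy-6-[(14E,16E)-octadeca-14,16-dien-1-yl]-3,6-dihydro-1,2-dioxin-3-yl]acetate (C6 epimer mixture), via C6 perhydrate 12 (not isolated)
Conditions: urea·H2O2 (1.2 equiv), squaramide of 9-amino-9-deoxy-epi-quinidine or -epi-quinine and 3,5-bis(trifluoromethyl)aniline (10 mol%, whichever pseudoenantiomer leads to the (3R) peroxide), toluene/CH2Cl2, −20 °C, dark
Reagents that add atoms: hydrogen peroxide (from its urea adduct), OO
Why: Proposed new method: the C6 ketone of 11 takes up H2O2 reversibly to give perhydrate 12, whose OOH group is hydrogen-bonded and deprotonated by the quinuclidine of the catalyst while the squaramide N–H bonds bind the ester carbonyl, and the terminal peroxide oxygen adds to C3, the β-carbon of the C2=C3 enoate, followed by protonation at C2 (peroxy-Michael addition). The closest known reaction types are the amine-mediated intramolecular conjugate addition of hydroperoxy ketals to enoates that gives 1,2-dioxane-3-acetates, the cinchona-catalysed intramolecular oxa-Michael addition of phenols to enoates, and the chiral-acid-catalysed peroxyhemiacetalisation/oxa-Michael cascade to 1,2,4-trioxanes. The one ring formed, the 3,6-dihydro-1,2-dioxine, closes in the 6-exo-trig mode. C3 is the only stereocenter fixed here and is controlled by the catalyst, which holds enoate and peroxide in one chiral pocket and exposes one face of C3; C6 arises as an equilibrating hemiketal (ring–chain tautomerism) and is left on purpose to step 5. The step needs O–C3 closure to outrun nucleophilic epoxidation at C4=C5 and base-induced Kornblum–DeLaMare cleavage: the cis C4=C5 alkene gives the tethered OOH a six-membered transition state only for C3, the weak amine base at low temperature generates little free hydroperoxide anion, and a 4E isomer cannot cyclise.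

**Step 5**
Reactants: 13 tert-butyl 2-[(3R)-6-hydroxy-6-[(14E,16E)-octadeca-14,16-dien-1-yl]-3,6-dihydro-1,2-dioxin-3-yl]acetate
Product: 14 (1R,5R)-1-[(14E,16E)-octadeca-14,16-dien-1-yl]-2,6,7-trioxabicyclo[3.2.2]non-8-en-3-one
Conditions: CSA (10 mol%), 4 Å MS, CH2Cl2, 0 °C to rt
Reagents that add atoms: none
Why: Proposed new method: acid ionises the C6 hemiketal of either epimer to the ring peroxycarbenium ion, the carbonyl oxygen of the tert-butyl ester on C3 adds to C6 across the ring, and the resulting tert-butyl dialkoxycarbenium ion loses 2-methylpropene, so both C6 epimers converge on the one bridged lactone whose C6–O bond is necessarily cis to the C3 side chain (bicyclic constraint, C3 untouched); the closest known reaction types are substitution of peroxyketals through peroxycarbenium ions and lactonisation of tert-butyl esters onto oxocarbenium or halonium ions with loss of 2-methylpropene.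

**Step 6**
Reactants: 14 (1R,5R)-1-[(14E,16E)-octadeca-14,16-dien-1-yl]-2,6,7-trioxabicyclo[3.2.2]non-8-en-3-one
Product: 16 xestin B (methyl 2-[(3R,6S)-6-methoxy-6-[(14E,16E)-octadeca-14,16-dien-1-yl]-3,6-dihydro-1,2-dioxin-3-yl]acetate), via carboxylic acid 15 (not isolated)
Conditions: MeOH, PPTS (5 mol%), −20 to 0 °C; then TMSCHN2, toluene/MeOH, 0 °C
Reagents that add atoms: methanol, CO; (trimethylsilyl)diazomethane, C[Si](C)(C)C=[N+]=[N-]
Why: Proposed new method: the strained tertiary acyloxy peroxyketal should solvolyse in methanol by alkyl–oxygen cleavage with the carboxylate leaving group still tethered over the face of C6 that it leaves, so methanol enters from the opposite face (inversion, as in the invertive alcoholysis of 1,6-anhydro sugars and of tertiary sialyl donors) and the methoxy group ends trans to the acetic acid chain, which is (6S); the weak buffered acid at low temperature should keep the product ketal from equilibrating, and the freed acid is methylated in the same flask (diazomethane-type esterification).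

**Compound list**

1 | furan | c1ccoc1 | starting material
2 | 1,12-dibromododecane | BrCCCCCCCCCCCCBr | starting material
3 | 2-furyllithium | [Li]c1ccco1 | intermediate
4 | 2-(12-bromododecyl)furan | BrCCCCCCCCCCCCc1ccco1 | intermediate
5 | (2E,4E)-hexa-2,4-dien-1-yl acetate (sorbyl acetate) | C/C=C/C=C/COC(C)=O | starting material
6 | [12-(furan-2-yl)dodecyl]magnesium bromide | Br[Mg]CCCCCCCCCCCCc1ccco1 | intermediate
7 | 2-[(14E,16E)-octadeca-14,16-dien-1-yl]furan | C/C=C/C=C/CCCCCCCCCCCCCc1ccco1 | intermediate
8 | (tert-butoxycarbonylmethylene)triphenylphosphorane | CC(C)(C)OC(=O)C=P(c1ccccc1)(c1ccccc1)c1ccccc1 | starting material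
9 | 1-[(14E,16E)-octadeca-14,16-dien-1-yl]-2,3,7-trioxabicyclo[2.2.1]hept-5-ene (furan endoperoxide, racemic) | C/C=C/C=C/CCCCCCCCCCCCCC12OOC(O1)C=C2 | intermediate
10 | (2Z,18E,20E)-4-oxodocosa-2,18,20-trienal | C/C=C/C=C/CCCCCCCCCCCCCC(=O)/C=C\C=O | intermediate
11 | tert-butyl (2E,4Z,20E,22E)-6-oxotetracosa-2,4,20,22-tetraenoate | C/C=C/C=C/CCCCCCCCCCCCCC(=O)/C=C\C=C\C(=O)OC(C)(C)C | intermediate
12 | tert-butyl (2E,4Z,20E,22E)-6-hydroperoxy-6-hydroxytetracosa-2,4,20,22-tetraenoate (C6 perhydrate, racemic) | C/C=C/C=C/CCCCCCCCCCCCCC(O)(OO)/C=C\C=C\C(=O)OC(C)(C)C | intermediate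
13 | tert-butyl 2-[(3R)-6-hydroxy-6-[(14E,16E)-octadeca-14,16-dien-1-yl]-3,6-dihydro-1,2-dioxin-3-yl]acetate (C6 epimer mixture) | C/C=C/C=C/CCCCCCCCCCCCCC1(O)C=C[C@@H](CC(=O)OC(C)(C)C)OO1 | intermediate
14 | (1R,5R)-1-[(14E,16E)-octadeca-14,16-dien-1-yl]-2,6,7-trioxabicyclo[3.2.2]non-8-en-3-one | C/C=C/C=C/CCCCCCCCCCCCC[C@]12OC(=O)C[C@H](C=C1)OO2 | intermediate
15 | 2-[(3R,6S)-6-methoxy-6-[(14E,16E)-octadeca-14,16-dien-1-yl]-3,6-dihydro-1,2-dioxin-3-yl]acetic acid | C/C=C/C=C/CCCCCCCCCCCCC[C@@]1(OC)C=C[C@@H](CC(=O)O)OO1 | intermediate
16 | xestin B, methyl 2-[(3R,6S)-6-methoxy-6-[(14E,16E)-octadeca-14,16-dien-1-yl]-3,6-dihydro-1,2-dioxin-3-yl]acetate | C/C=C/C=C/CCCCCCCCCCCCC[C@@]1(OC)C=C[C@@H](CC(=O)OC)OO1 | target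

**Step count and risks**

Total step count: 6. Longest linear sequence: 6 steps (from furan 1).

Steps most likely to fail:

Step 4 (Proposed new method). The enone may be epoxidised by free hydroperoxide or isomerised from cis to trans by the amine before the perhydrate cyclises. Facial discrimination at C3 may be poor, and the dioxinol may be cleaved by base. The fallback sets out from 11 and uses known chemistry only. Peroxyketalisation with urea·H2O2 and Sc(OTf)3 in MeOH should give the hydroperoxy methyl ketal tert-butyl (2E,4Z,20E,22E)-6-hydroperoxy-6-methoxytetracosa-2,4,20,22-tetraenoate F1. Amine-mediated intramolecular hydroperoxide conjugate addition (Et2NH, CF3CH2OH) should close the ring to the racemic tert-butyl 2-[6-methoxy-6-[(14E,16E)-octadeca-14,16-dien-1-yl]-3,6-dihydro-1,2-dioxin-3-yl]acetate F2 as both C6 epimers. TsOH in MeOH at 40 °C should exchange the tert-butyl for the methyl ester and equilibrate C6, giving racemic xestin B F3 and its racemic C6 epimer F4. These are separated on silica, F4 being re-equilibrated in acidic methanol. Resolution of F3 by HPLC on a chiral stationary phase comes back to the route at 16.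

Step 5 (Proposed new method). The ester may fail to capture the peroxycarbenium ion, which may instead lose a proton or oligomerise, or the open hydroperoxide tautomer may undergo acid-induced Hock-type cleavage. The fallback sets out from 13. The known acid-catalysed ketalisation of dioxinols in methanol (TsOH, MeOH, rt to 40 °C), with concurrent exchange of the tert-butyl for the methyl ester, should give 16 under thermodynamic control. It forms together with its epimer methyl 2-[(3R,6R)-6-methoxy-6-[(14E,16E)-octadeca-14,16-dien-1-yl]-3,6-dihydro-1,2-dioxin-3-yl]acetate F5. The two are separated by chromatography and F5 is resubmitted to the same conditions. The fallback comes back to the route at 16.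

Step 6 (Proposed new method). Inversion may be lost through a free, conformationally relaxed peroxycarbenium ion, acyl–oxygen cleavage may compete, or the product ketal may equilibrate. The fallback sets out from 14 and gives up kinetic control. Hydrolytic opening (AcOH/THF/H2O) should give the dioxinol acid 2-[(3R)-6-hydroxy-6-[(14E,16E)-octadeca-14,16-dien-1-yl]-3,6-dihydro-1,2-dioxin-3-yl]acetic acid F6. TMSCHN2 then gives the methyl ester methyl 2-[(3R)-6-hydroxy-6-[(14E,16E)-octadeca-14,16-dien-1-yl]-3,6-dihydro-1,2-dioxin-3-yl]acetate F7. Equilibrating ketalisation (TsOH, MeOH) should give 16 and its epimer methyl 2-[(3R,6R)-6-methoxy-6-[(14E,16E)-octadeca-14,16-dien-1-yl]-3,6-dihydro-1,2-dioxin-3-yl]acetate F8. These are separated by chromatography with recycling of F8, and the fallback comes back to the route at 16.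

**Further compounds**

F1 | step 4 | tert-butyl (2E,4Z,20E,22E)-6-hydroperoxy-6-methoxytetracosa-2,4,20,22-tetraenoate (racemic) | C/C=C/C=C/CCCCCCCCCCCCCC(OC)(OO)/C=C\C=C\C(=O)OC(C)(C)C
F2 | step 4 | tert-butyl 2-[6-methoxy-6-[(14E,16E)-octadeca-14,16-dien-1-yl]-3,6-dihydro-1,2-dioxin-3-yl]acetate (racemic, both C6 epimers) | C/C=C/C=C/CCCCCCCCCCCCCC1(OC)C=CC(CC(=O)OC(C)(C)C)OO1
F3 | step 4 | racemic xestin B, methyl 2-[(3R*,6S*)-6-methoxy-6-[(14E,16E)-octadeca-14,16-dien-1-yl]-3,6-dihydro-1,2-dioxin-3-yl]acetate (racemate, one enantiomer drawn) | C/C=C/C=C/CCCCCCCCCCCCC[C@@]1(OC)C=C[C@@H](CC(=O)OC)OO1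
F4 | step 4 | methyl 2-[(3R*,6R*)-6-methoxy-6-[(14E,16E)-octadeca-14,16-dien-1-yl]-3,6-dihydro-1,2-dioxin-3-yl]acetate (racemate, one enantiomer drawn) | C/C=C/C=C/CCCCCCCCCCCCC[C@]1(OC)C=C[C@@H](CC(=O)OC)OO1
F5 | step 5 | methyl 2-[(3R,6R)-6-methoxy-6-[(14E,16E)-octadeca-14,16-dien-1-yl]-3,6-dihydro-1,2-dioxin-3-yl]acetate | C/C=C/C=C/CCCCCCCCCCCCC[C@]1(OC)C=C[C@@H](CC(=O)OC)OO1
F6 | step 6 | 2-[(3R)-6-hydroxy-6-[(14E,16E)-octadeca-14,16-dien-1-yl]-3,6-dihydro-1,2-dioxin-3-yl]acetic acid (C6 epimer mixture) | C/C=C/C=C/CCCCCCCCCCCCCC1(O)C=C[C@@H](CC(=O)O)OO1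
F7 | step 6 | methyl 2-[(3R)-6-hydroxy-6-[(14E,16E)-octadeca-14,16-dien-1-yl]-3,6-dihydro-1,2-dioxin-3-yl]acetate (C6 epimer mixture) | C/C=C/C=C/CCCCCCCCCCCCCC1(O)C=C[C@@H](CC(=O)OC)OO1
F8 | step 6 | methyl 2-[(3R,6R)-6-methoxy-6-[(14E,16E)-octadeca-14,16-dien-1-yl]-3,6-dihydro-1,2-dioxin-3-yl]acetate | C/C=C/C=C/CCCCCCCCCCCCC[C@]1(OC)C=C[C@@H](CC(=O)OC)OO1
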